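**Plan**

- Retrosynthetic cuts: C8–C9 (sp3–sp2 coupling of a 6-vinyl dioxane with an E-alkenyl iodide), the exocyclic C7=C8 (methylenation of a C7 aldehyde obtained by glycol cleavage), then the ring bond O1–C6, then O2–C3 (SN2 perhydrolysis), then C2–C3 (aldol).
- Enabling feature: in the ring O1–O2–C3–C4–C5–C6 an OOH on C3 lies six atoms from C6. C6 is quaternary (methyl plus exocyclic C7), so C6–C7 can be held as an oxirane. Opening it at C6 by the peroxide oxygen is a 6-exo-tet closure that leaves the C7 oxygen outside the ring as the handle for the side chain.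
- Forward order: geraniol supplies C3–C8 and the C6 methyl; it is epoxidised, cut to the C3 aldehyde, extended by C1/C2, converted to the C3 hydroperoxide, and the 1,2-dioxane is closed. The cyclohexene ring is bought in. The C7,C8-diol becomes a vinyl group, C1 is oxidised to the methyl ester, and the C11 alkenyl iodide is joined last.
- Stereochemistry: C6 comes from the Sharpless epoxidation and is inverted in the ring closure. C2 and C3 come from an Evans syn-aldol, with C3 inverted by the peroxide SN2. The E-alkene comes from syn-carboalumination of a terminal alkyne.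

Key step: step 9

**Route**

Step 1
Reactants: 1 geraniol
Product: 2 (2S,3S)-2,3-epoxygeraniol
Conditions: Ti(OiPr)4 (cat.), L-(+)-diethyl tartrate (cat.), tBuOOH, 4 Å MS, CH2Cl2, −20 °C
Reagents that add atoms: tert-butyl hydroperoxide, CC(C)(C)OO
Why: Sharpless asymmetric epoxidation: the allylic hydroxyl anchors the substrate on the Ti(OiPr)4/tartrate catalyst so that only the 2,3-alkene reacts, and the L-(+)-tartrate should deliver oxygen to the face that gives the (2S,3S) oxirane, which fixes the future C6.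

Step 2
Reactants: 2 (2S,3S)-2,3-epoxygeraniol
Product: 3 tert-butyl(dimethyl){[(2S,3S)-3-methyl-3-(4-methylpent-3-en-1-yl)oxiran-2-yl]methoxy}silane
Conditions: TBSCl, imidazole, DMF, 0 °C to rt
Reagents that add atoms: tert-butyl(chloro)dimethylsilane, CC(C)(C)[Si](C)(C)Cl
Why: Standard silyl ether formation masks the primary hydroxyl so that it cannot quench the boron enolate of step 4; no stereocentre is touched.

Step 3
Reactants: 3 silyl ether of epoxygeraniol
Product: 5 3-[(2S,3S)-3-{[tert-butyl(dimethyl)silyl]oxymethyl}-2-methyloxiran-2-yl]propanal, via secondary ozonide 4 (not isolated)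
Conditions: O3, CH2Cl2, −78 °C; then Me2S, −78 °C to rt
Reagents that add atoms: ozone, [O-][O+]=O
Why: Ozonolysis with reductive work-up cleaves the only remaining alkene to the aldehyde (future C3) and acetone, while the oxirane and the silyl ether are inert to ozone and dimethyl sulfide.

Step 4
Reactants: 5 epoxy aldehyde; 6 (4S)-4-benzyl-3-propanoyl-1,3-oxazolidin-2-one
Product: 8 (4S)-4-benzyl-3-[(2S,3R)-5-[(2S,3S)-3-{[tert-butyl(dimethyl)silyl]oxymethyl}-2-methyloxiran-2-yl]-3-hydroxy-2-methylpentanoyl]-1,3-oxazolidin-2-one, via dibutylboron Z-enolate 7 (not isolated)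
Conditions: 6, Bu2BOTf, iPr2NEt, CH2Cl2, 0 °C; then 5, −78 to 0 °C; pH 7 buffer, MeOH, 30% H2O2, 0 °C
Reagents that add atoms: none
Why: Evans syn-aldol reaction: the Z-boron enolate adds through a closed Zimmerman–Traxler chair in which the benzyl group of the auxiliary blocks one enolate face, so the 2S,3R syn adduct should form irrespective of the remote oxirane, which survives because the boron triflate is consumed in enolate formation before the aldehyde is added.

Step 5
Reactants: 8 aldol adduct
Product: 9 (2R,3R)-5-[(2S,3S)-3-{[tert-butyl(dimethyl)silyl]oxymethyl}-2-methyloxiran-2-yl]-2-methylpentane-1,3-diol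
Conditions: LiBH4, MeOH (1 equiv), THF, 0 °C
Reagents that add atoms: none
Why: Reductive cleavage of the N-acyl oxazolidinone with LiBH4 gives the primary alcohol and returns the auxiliary; removing the carbonyl here prevents beta-elimination in the later substitution at C3, and the trisubstituted oxirane should not be opened by borohydride at 0 °C.

Step 6
Reactants: 9 diol
Product: 10 (2R,3R)-1-{[tert-butyl(dimethyl)silyl]oxy}-5-[(2S,3S)-3-{[tert-butyl(dimethyl)silyl]oxymethyl}-2-methyloxiran-2-yl]-2-methylpentan-3-ol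
Conditions: TBSCl (1.05 equiv), imidazole, CH2Cl2, −10 to 0 °C
Reagents that add atoms: tert-butyl(chloro)dimethylsilane, CC(C)(C)[Si](C)(C)Cl
Why: Selective silylation: the primary hydroxyl reacts much faster than the secondary one at low temperature, leaving the C3 hydroxyl free.

Step 7
Reactants: 10 secondary alcohol
Product: 11 (2R,3R)-1-{[tert-butyl(dimethyl)silyl]oxy}-5-[(2S,3S)-3-{[tert-butyl(dimethyl)silyl]oxymethyl}-2-methyloxiran-2-yl]-2-methylpentan-3-yl methanesulfonate
Conditions: MsCl, Et3N, CH2Cl2, 0 °C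
Reagents that add atoms: methanesulfonyl chloride, CS(=O)(=O)Cl
Why: Sulfonylation of the secondary alcohol forms only an O–S bond, so C3 keeps its configuration and becomes a leaving-group carbon.

Step 8
Reactants: 11 methanesulfonate
Product: 12 tert-butyl{[(2R,3S)-5-[(2S,3S)-3-{[tert-butyl(dimethyl)silyl]oxymethyl}-2-methyloxiran-2-yl]-3-hydroperoxy-2-methylpentyl]oxy}dimethylsilane
Conditions: 50% aq H2O2 (excess), KOH, MeOH/THF, 0 °C to rt; cold neutral work-up, used directly
Reagents that add atoms: hydrogen peroxide, OO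
Why: SN2 perhydrolysis of a secondary methanesulfonate: the hydroperoxide anion (an alpha-effect nucleophile) displaces the sulfonate with inversion, turning 3R into 3S, while the trisubstituted oxirane is inert to base and no carbonyl is present to promote elimination.

Step 9
Reactants: 12 epoxy hydroperoxide
Product: 13 (1S)-2-{[tert-butyl(dimethyl)silyl]oxy}-1-[(3R,6S)-6-[(2R)-1-{[tert-butyl(dimethyl)silyl]oxy}propan-2-yl]-3-methyl-1,2-dioxan-3-yl]ethan-1-ol
Conditions: (+)-camphor-10-sulfonic acid (10 mol%), CH2Cl2, 0 °C to rt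
Reagents that add atoms: none
Why: The sulfonic acid protonates the oxirane oxygen, the tertiary C–O bond lengthens, and the terminal oxygen of the C3 hydroperoxide attacks the tertiary oxirane carbon from the side opposite the departing oxygen in a borderline SN2 epoxide opening. The closest known reaction type is the acid-catalysed intramolecular opening of epoxides by hydroperoxides, which gives hydroxyalkyl 1,2-dioxolanes and 1,2-dioxanes. The one ring formed, the 1,2-dioxane, closes in the 6-exo-tet mode. The new quaternary stereocentre C6 is fixed by inversion of the oxirane carbon set in step 1, so C7 ends up cis to the C3 substituent regardless of chair preferences, while C7 keeps its configuration and C2 and C3 are untouched. The step needs attack at the tertiary carbon (six-membered ring) in preference to the secondary carbon (seven-membered ring) and to Meinwald rearrangement; this is secured by the greater positive charge at the fully substituted carbon, the smaller ring, the inductive deactivation of C7 by the neighbouring silyloxymethyl group and the non-nucleophilic solvent.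

Step 10
Reactants: 13 bis-silylated dioxane
Product: 14 (1S)-1-[(3R,6S)-6-[(2R)-1-hydroxypropan-2-yl]-3-methyl-1,2-dioxan-3-yl]ethane-1,2-diol
Conditions: HF·pyridine, pyridine, THF, 0 °C to rt
Reagents that add atoms: none
Why: Fluoride-mediated desilylation removes both silyl ethers under non-basic, non-reducing conditions that leave the dialkyl peroxide intact and expose the 1,2-diol.

Step 11
Reactants: 14 triol
Product: 15 (3R,6S)-6-[(2R)-1-hydroxypropan-2-yl]-3-methyl-1,2-dioxane-3-carbaldehyde
Conditions: NaIO4, THF/H2O (pH 7 phosphate buffer), 0 °C to rt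
Reagents that add atoms: none
Why: Periodate glycol cleavage excises the terminal carbinol carbon as formaldehyde and leaves the aldehyde on the quaternary carbon, which cannot epimerise; the isolated primary alcohol and the peroxide are not oxidised.

Step 12
Reactants: 15 hydroxy aldehyde
Product: 16 (2R)-2-[(3S,6R)-6-ethenyl-6-methyl-1,2-dioxan-3-yl]propan-1-ol
Conditions: Ph3PCH3Br (2.5 equiv), KN(SiMe3)2, THF, 0 °C; then 15, −78 to 0 °C
Reagents that add atoms: methyltriphenylphosphonium bromide, C[P+](c1ccccc1)(c1ccccc1)c1ccccc1.[Br-]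
Why: Wittig methylenation: the non-stabilised ylide, used in excess because the free hydroxyl consumes one equivalent, converts the non-enolisable alpha-peroxy aldehyde into the vinyl group without reducing the O–O bond.

Step 13
Reactants: 16 vinyl alcohol
Product: 17 (2S)-2-[(3S,6R)-6-ethenyl-6-methyl-1,2-dioxan-3-yl]propanoic acid
Conditions: TEMPO (cat.), PhI(OAc)2 (2.2 equiv), MeCN/H2O, rt
Reagents that add atoms: water, O
Why: Nitroxyl-catalysed oxidation takes the primary alcohol through the aldehyde hydrate to the acid under near-neutral conditions that spare the vinyl group and the peroxide and should not epimerise C2.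

Step 14
Reactants: 17 acid
Product: 18 methyl (2S)-2-[(3S,6R)-6-ethenyl-6-methyl-1,2-dioxan-3-yl]propanoate
Conditions: Me3SiCHN2, MeOH/toluene, 0 °C
Reagents that add atoms: trimethylsilyldiazomethane, C[Si](C)(C)C=[N+]=[N-]
Why: Esterification with trimethylsilyldiazomethane in methanol methylates the acid without base, so retro-oxa-Michael opening of the beta-peroxy ester is avoided.

Step 15
Reactants: 19 4-(2,6,6-trimethylcyclohex-1-en-1-yl)butan-2-one (dihydro-beta-ionone)
Product: 21 2-(but-3-yn-1-yl)-1,3,3-trimethylcyclohex-1-ene, via enol diethyl phosphate 20 (not isolated)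
Conditions: LiN(iPr)2, THF, −78 °C; ClP(O)(OEt)2, −78 °C to rt; LiN(iPr)2 (2.3 equiv), −78 °C to rt
Reagents that add atoms: none
Why: Methyl ketone to terminal alkyne conversion: kinetic deprotonation gives the less substituted enolate, which is trapped on oxygen as the enol phosphate, and further amide base effects beta-elimination to the alkyne.

Step 16
Reactants: 21 terminal alkyne
Product: 23 2-[(3E)-4-iodo-3-methylbut-3-en-1-yl]-1,3,3-trimethylcyclohex-1-ene, via dimethylalkenylalane 22 (not isolated)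
Conditions: AlMe3, Cp2ZrCl2, CH2Cl2, 0 °C to rt; then I2, THF, −30 to 0 °C
Reagents that add atoms: trimethylaluminium, C[Al](C)C; iodine, II
Why: Negishi carboalumination catalysed by Cp2ZrCl2 adds methyl and aluminium syn across the terminal alkyne with aluminium at the terminus, and iodinolysis with retention gives the E-alkenyl iodide; the tetrasubstituted ring alkene does not react.

Step 17
Reactants: 18 vinyl dioxane ester; 23 E-alkenyl iodide
Product: 25 methyl (2S)-2-[(3S,6S)-6-methyl-6-[(3E)-4-methyl-6-(2,6,6-trimethylcyclohex-1-en-1-yl)hex-3-en-1-yl]-1,2-dioxan-3-yl]propanoate, via B-alkyl-9-BBN adduct 24 (not isolated)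
Conditions: 18, 9-BBN-H dimer, THF, 0 °C to rt; then 23, PdCl2(dppf) (cat.), AsPh3, aq K3PO4, DMF, rt
Reagents that add atoms: none
Why: B-alkyl Suzuki–Miyaura coupling: 9-BBN hydroborates only the monosubstituted vinyl group at its terminus and the alkyl group is transferred to palladium under mild phosphate base with retention of the E geometry, forming C8–C9; dialkyl peroxides and methyl esters are expected to tolerate 9-BBN and these room-temperature conditions.

**Compound list**

1 | geraniol, (2E)-3,7-dimethylocta-2,6-dien-1-ol | CC(C)=CCC/C(C)=C/CO | starting material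
2 | [(2S,3S)-3-methyl-3-(4-methylpent-3-en-1-yl)oxiran-2-yl]methanol | CC(C)=CCC[C@@]1(C)[C@H](CO)O1 | intermediate
3 | tert-butyl(dimethyl){[(2S,3S)-3-methyl-3-(4-methylpent-3-en-1-yl)oxiran-2-yl]methoxy}silane | CC(C)=CCC[C@@]1(C)[C@H](CO[Si](C)(C)C(C)(C)C)O1 | intermediate
4 | 3-{2-[(2S,3S)-3-{[tert-butyl(dimethyl)silyl]oxymethyl}-2-methyloxiran-2-yl]ethyl}-5,5-dimethyl-1,2,4-trioxolane (both epimers at the trioxolane carbon) | CC1(C)OOC(CC[C@@]2(C)[C@H](CO[Si](C)(C)C(C)(C)C)O2)O1 | intermediate
5 | 3-[(2S,3S)-3-{[tert-butyl(dimethyl)silyl]oxymethyl}-2-methyloxiran-2-yl]propanal | O=CCC[C@@]1(C)[C@H](CO[Si](C)(C)C(C)(C)C)O1 | intermediate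
6 | (4S)-4-benzyl-3-propanoyl-1,3-oxazolidin-2-one | CCC(=O)N1[C@@H](Cc2ccccc2)COC1=O | starting material
7 | dibutylboron Z-enolate of 6 | C/C=C(\OB(CCCC)CCCC)N1[C@@H](Cc2ccccc2)COC1=O | intermediate
8 | (4S)-4-benzyl-3-[(2S,3R)-5-[(2S,3S)-3-{[tert-butyl(dimethyl)silyl]oxymethyl}-2-methyloxiran-2-yl]-3-hydroxy-2-methylpentanoyl]-1,3-oxazolidin-2-one | O=C(N1[C@@H](Cc2ccccc2)COC1=O)[C@@H](C)[C@H](O)CC[C@@]3(C)[C@H](CO[Si](C)(C)C(C)(C)C)O3 | intermediate
9 | (2R,3R)-5-[(2S,3S)-3-{[tert-butyl(dimethyl)silyl]oxymethyl}-2-methyloxiran-2-yl]-2-methylpentane-1,3-diol | OC[C@@H](C)[C@H](O)CC[C@@]1(C)[C@H](CO[Si](C)(C)C(C)(C)C)O1 | intermediate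
10 | (2R,3R)-1-{[tert-butyl(dimethyl)silyl]oxy}-5-[(2S,3S)-3-{[tert-butyl(dimethyl)silyl]oxymethyl}-2-methyloxiran-2-yl]-2-methylpentan-3-ol | CC(C)(C)[Si](C)(C)OC[C@@H](C)[C@H](O)CC[C@@]1(C)[C@H](CO[Si](C)(C)C(C)(C)C)O1 | intermediate
11 | (2R,3R)-1-{[tert-butyl(dimethyl)silyl]oxy}-5-[(2S,3S)-3-{[tert-butyl(dimethyl)silyl]oxymethyl}-2-methyloxiran-2-yl]-2-methylpentan-3-yl methanesulfonate | CC(C)(C)[Si](C)(C)OC[C@@H](C)[C@H](OS(C)(=O)=O)CC[C@@]1(C)[C@H](CO[Si](C)(C)C(C)(C)C)O1 | intermediate
12 | tert-butyl{[(2R,3S)-5-[(2S,3S)-3-{[tert-butyl(dimethyl)silyl]oxymethyl}-2-methyloxiran-2-yl]-3-hydroperoxy-2-methylpentyl]oxy}dimethylsilane | CC(C)(C)[Si](C)(C)OC[C@@H](C)[C@@H](OO)CC[C@@]1(C)[C@H](CO[Si](C)(C)C(C)(C)C)O1 | intermediate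
13 | (1S)-2-{[tert-butyl(dimethyl)silyl]oxy}-1-[(3R,6S)-6-[(2R)-1-{[tert-butyl(dimethyl)silyl]oxy}propan-2-yl]-3-methyl-1,2-dioxan-3-yl]ethan-1-ol | CC(C)(C)[Si](C)(C)OC[C@@H](C)[C@@H]1CC[C@](C)([C@@H](O)CO[Si](C)(C)C(C)(C)C)OO1 | intermediate
14 | (1S)-1-[(3R,6S)-6-[(2R)-1-hydroxypropan-2-yl]-3-methyl-1,2-dioxan-3-yl]ethane-1,2-diol | OC[C@@H](C)[C@@H]1CC[C@](C)([C@@H](O)CO)OO1 | intermediate
15 | (3R,6S)-6-[(2R)-1-hydroxypropan-2-yl]-3-methyl-1,2-dioxane-3-carbaldehyde | OC[C@@H](C)[C@@H]1CC[C@](C)(C=O)OO1 | intermediate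
16 | (2R)-2-[(3S,6R)-6-ethenyl-6-methyl-1,2-dioxan-3-yl]propan-1-ol | OC[C@@H](C)[C@@H]1CC[C@](C)(C=C)OO1 | intermediate
17 | (2S)-2-[(3S,6R)-6-ethenyl-6-methyl-1,2-dioxan-3-yl]propanoic acid | OC(=O)[C@@H](C)[C@@H]1CC[C@](C)(C=C)OO1 | intermediate
18 | methyl (2S)-2-[(3S,6R)-6-ethenyl-6-methyl-1,2-dioxan-3-yl]propanoate | COC(=O)[C@@H](C)[C@@H]1CC[C@](C)(C=C)OO1 | intermediate
19 | 4-(2,6,6-trimethylcyclohex-1-en-1-yl)butan-2-one (dihydro-beta-ionone) | CC(=O)CCC1=C(C)CCCC1(C)C | starting material
20 | diethyl 4-(2,6,6-trimethylcyclohex-1-en-1-yl)but-1-en-2-yl phosphate | C=C(OP(=O)(OCC)OCC)CCC1=C(C)CCCC1(C)C | intermediate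
21 | 2-(but-3-yn-1-yl)-1,3,3-trimethylcyclohex-1-ene | C#CCCC1=C(C)CCCC1(C)C | intermediate
22 | dimethyl[(1E)-2-methyl-4-(2,6,6-trimethylcyclohex-1-en-1-yl)but-1-en-1-yl]alumane | C[Al](C)/C=C(\C)CCC1=C(C)CCCC1(C)C | intermediate
23 | 2-[(3E)-4-iodo-3-methylbut-3-en-1-yl]-1,3,3-trimethylcyclohex-1-ene | I/C=C(\C)CCC1=C(C)CCCC1(C)C | intermediate
24 | methyl (2S)-2-[(3S,6S)-6-[2-(9-borabicyclo[3.3.1]nonan-9-yl)ethyl]-6-methyl-1,2-dioxan-3-yl]propanoate | COC(=O)[C@@H](C)[C@@H]1CC[C@](C)(CCB2C3CCCC2CCC3)OO1 | intermediate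
25 | methyl (2S)-2-[(3S,6S)-6-methyl-6-[(3E)-4-methyl-6-(2,6,6-trimethylcyclohex-1-en-1-yl)hex-3-en-1-yl]-1,2-dioxan-3-yl]propanoate | COC(=O)[C@@H](C)[C@@H]1CC[C@](C)(CC/C=C(\C)CCC2=C(C)CCCC2(C)C)OO1 | target

**Step count and risks**

Total step count: 17. Longest linear sequence: 15 steps (steps 1 to 14, then step 17).

Steps most likely to fail:

1. Step 8. Substitution at the beta-branched secondary carbon may be slow, so that E2 loss of methanesulfonate and base-induced decomposition of the secondary hydroperoxide (Kornblum–DeLaMare type) take over. The fallback sets out from 11 and comes back at 12. It transfers a masked, weakly basic peroxide instead of free hydrogen peroxide: 11 would be treated with 2-methoxyprop-2-yl hydroperoxide and CsOH in DMF at 0 °C, which should give with inversion the 2-methoxyprop-2-yl peroxyketal F1. Aqueous acetic acid in THF at 0 °C would then release the hydroperoxide 12.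

2. Step 17. The O–O bond may be cleaved reductively by zerovalent palladium or by the borane, and the phosphate base may open the beta-peroxy ester by retro-oxa-Michael reaction. The fallback sets out from 15 (with 19 as the source of the chain) and comes back at 25. It replaces the metal-catalysed coupling by olefination and selective diimide reduction. CH2=CHMgBr would add to 19 to give 3-methyl-5-(2,6,6-trimethylcyclohex-1-en-1-yl)pent-1-en-3-ol F3, and Ph3P·HBr would convert this with allylic transposition into [(2E)-3-methyl-5-(2,6,6-trimethylcyclohex-1-en-1-yl)pent-2-en-1-yl]triphenylphosphonium bromide F4. Its ylide (KN(SiMe3)2, THF, −78 °C) would react with 15 in a Wittig reaction to give the 1,3-diene alcohol F5. Diimide (2-nitrobenzenesulfonyl hydrazide, Et3N, CH2Cl2, rt) should saturate only the disubstituted C7=C8 alkene to give the chain-complete alcohol F6. TEMPO/PhI(OAc)2 would give the acid F7, and Me3SiCHN2 in methanol would give 25.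

3. Step 9. The peroxide oxygen may attack the secondary oxirane carbon to give the seven-membered ring, or the acid may trigger a hydride or alkyl shift of the oxirane (Meinwald rearrangement) before the ring closes. The fallback sets out from 11 and comes back at 13; it closes the same ring through the other C–O bond. The oxirane of 11 would be opened at its tertiary carbon by anhydrous ethereal H2O2 with catalytic H3PMo12O40 (inversion at C6), to give (2R,3R,6R,7S)-1,8-bis{[tert-butyl(dimethyl)silyl]oxy}-6-hydroperoxy-7-hydroxy-2,6-dimethyloctan-3-yl methanesulfonate F2. KOtBu with 18-crown-6 in toluene at 0 °C would then close the dioxane by 6-exo-tet displacement of the methanesulfonate by the peroxide anion with inversion at C3, giving 13.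

Further compounds
F1 | step 8 | tert-butyl{[(2R,3S)-5-[(2S,3S)-3-{[tert-butyl(dimethyl)silyl]oxymethyl}-2-methyloxiran-2-yl]-3-[(2-methoxypropan-2-yl)peroxy]-2-methylpentyl]oxy}dimethylsilane | CC(C)(C)[Si](C)(C)OC[C@@H](C)[C@@H](OOC(C)(C)OC)CC[C@@]1(C)[C@H](CO[Si](C)(C)C(C)(C)C)O1
F2 | step 9 | (2R,3R,6R,7S)-1,8-bis{[tert-butyl(dimethyl)silyl]oxy}-6-hydroperoxy-7-hydroxy-2,6-dimethyloctan-3-yl methanesulfonate | CC(C)(C)[Si](C)(C)OC[C@@H](C)[C@H](OS(C)(=O)=O)CC[C@@](C)(OO)[C@@H](O)CO[Si](C)(C)C(C)(C)C
F3 | step 17 | 3-methyl-5-(2,6,6-trimethylcyclohex-1-en-1-yl)pent-1-en-3-ol | CC(O)(C=C)CCC1=C(C)CCCC1(C)C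
F4 | step 17 | [(2E)-3-methyl-5-(2,6,6-trimethylcyclohex-1-en-1-yl)pent-2-en-1-yl]triphenylphosphonium bromide | C/C(CCC1=C(C)CCCC1(C)C)=C\C[P+](c1ccccc1)(c1ccccc1)c1ccccc1.[Br-]
F5 | step 17 | (2R)-2-[(3S,6R)-6-methyl-6-[(3E)-4-methyl-6-(2,6,6-trimethylcyclohex-1-en-1-yl)hexa-1,3-dien-1-yl]-1,2-dioxan-3-yl]propan-1-ol (1-ene geometry mixed) | OC[C@@H](C)[C@@H]1CC[C@](C)(C=C/C=C(\C)CCC2=C(C)CCCC2(C)C)OO1
F6 | step 17 | (2R)-2-[(3S,6S)-6-methyl-6-[(3E)-4-methyl-6-(2,6,6-trimethylcyclohex-1-en-1-yl)hex-3-en-1-yl]-1,2-dioxan-3-yl]propan-1-ol | OC[C@@H](C)[C@@H]1CC[C@](C)(CC/C=C(\C)CCC2=C(C)CCCC2(C)C)OO1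
F7 | step 17 | (2S)-2-[(3S,6S)-6-methyl-6-[(3E)-4-methyl-6-(2,6,6-trimethylcyclohex-1-en-1-yl)hex-3-en-1-yl]-1,2-dioxan-3-yl]propanoic acid | OC(=O)[C@@H](C)[C@@H]1CC[C@](C)(CC/C=C(\C)CCC2=C(C)CCCC2(C)C)OO1
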